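I began with the easy step, which was to ask how fast the solid substrate can enter the solution.

    dissolved substrate + partner → target (k1 = 3.4 M⁻¹ min⁻¹)
    2 dissolved substrate → side product (k2 = 15 M⁻¹ min⁻¹)
    solid substrate ⇌ dissolved substrate, rate k3*(cs3 - [dissolved substrate]) while solid is left; crystals form when [dissolved substrate] > cs3 (cs3 = 2.8 mM, k3 = 0.0022 min⁻¹)
    solid product ⇌ target, rate k4*(cs4 - [target]) while solid is left; crystals form when [target] > cs4 (cs4 = 9.0 mM, k4 = 0.044 min⁻¹)

solid substrate 23 mM; partner 34.5 mM; time 50 h

* the target and solid product together standing at 50 h, as a percentage of the solid substrate charged
* concentration of dissolved substrate in solution at 50 h, in percent of saturation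

- a species is counted by the solid substrate in it: one side product counts as two
- amounts and yields of target count solid product too
- for a step with 2 of a species take k times the square, and two of it per event
- given per volume of solution although it is solid: solid substrate, solid product
- at the start none of the solid substrate is in solution
- dissolved substrate means what is dissolved; the solid is not counted in it
- run time (flask): 50 h

Into an empty solution the solid substrate dissolves at v, its dissolution coefficient times its solubility. The dissolved substrate then meets the partner, taken as charged, with a half-life of 0.098 h, far shorter than the 5.25 h in which dissolution by itself closes half the gap to saturation, so I treated dissolution as the rate-limiting step and followed the rate.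

v = 0.00616 mM min⁻¹

C = v × 50 h / 23 mM = 80.3%

This C, the share of the charge that v delivers by the asked time, is what I call the dissolution ceiling. It stands below the whole charge, so I expected solid to remain and dissolution to continue to the end. Two factors stand between C and the yield: f, the part of v kept once dissolved substrate stands in solution, and g, the share of what dissolves that reaches target and is not lost to side product. I balanced delivery against capture by the partner at both ends, taking the partner at the end as lowered by what v delivers.

start: f = 98.2%, g = 98.7%

end, partner at 16.0 mM: f = 96.1%, g = 94.4%

y = C × mean f × mean g = 75.3%

The missing part of f at the end gave me a saturation of 3.88%.

The forecast gave 75.9% and 3.5%, holding that “Dissolution is the slow step”; my yield stood lower and my saturation higher.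

The flask gave 76.0% and 3.48% at 50 h, so the forecast held within its margin. Solid substrate still stood at 21.6% of the charge at 50.0 h, so this flask was still dissolving when it was read, and its yield came to 94.6% of C.

The neighbour flask with 92 mM of solid substrate has the same v, so its larger charge gives it a ceiling of 20.1%. Computed, that neighbour flask gave 19.0%, with 80.4% of its solid substrate still there.

The numbers of this flask were chosen freely; the rest is arithmetic.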